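## Analysis of the target

Plakortolide Q (29) is a 1,2-dioxane that is cis-fused along C3–C4 to a γ-butyrolactone. On C6 it carries a methyl group and a ten-carbon chain that ends in an (E,E)-1-phenylbuta-1,3-diene. The numbering used throughout is C1 (lactone carbonyl), C2, C3 (H, bonded to peroxide oxygen O2), C4 (methyl, lactone oxygen), C5, C6 (methyl, peroxide oxygen O1), the chain C7–C16, and phenyl on C16. The three stereocentres are 3R, 4R and 6S: C2 on C3 and the lactone oxygen on C4 are cis (the ring fusion), and the lactone oxygen on C4 and C7 on C6 lie on the same face of the dioxane, with both methyl groups on the other face. The O–O bond does not survive low-valent metals, hydrogenation or long contact with phosphines; the C2 protons are acidic enough for base to expel O2 from C3 by retro-conjugate addition; and the diene is lost to diimide, acid or radicals. The hard centre is C6: a fully substituted, peroxide-bearing carbon with no neighbouring group to direct the entry of oxygen, 1,3 to the equally substituted C4. The strategy rests on the 1,3-cis (diaxial) placement of the C4 oxygen and C7: one carbonyl carbon, C8, can span them as a δ-lactone O–C8(=O)–C7, which makes the dioxane one ring of a bicyclo[3.3.1] system in which the C4/C6 relationship is fixed by connectivity. C8 is also the second carbon of the chain, so the bridge can be opened and extended once it has done its work.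

## Retrosynthetic reasoning

**C13=C14.** The diene is cut first, to aldehyde 23 and cinnamyl sulfone 27. It has to be made last because it would not survive the saturation of C8=C9 or the acid step. The forward olefination must give the E geometry and must not enolise the lactone.

**Lactone C1–O(C4), C13 oxidation level, C8–C9.** Aldehyde 23 comes from alcohol 22, and 22 from the monocyclic hydroxy ester 20, in which the C4 hydroxyl is free and C1 is a tert-butyl ester. One acid treatment should cleave the ester, close the γ-lactone onto the cis C4 hydroxyl and free the primary alcohol. Ester 20 comes from alkene 19 by saturation of C8=C9.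

**C8=C9.** Alkene 19 is cut to lactol 14 and phosphonium salt 17 (ylide 18). The cut is made here because C8 is the carbonyl carbon of the temporary bridge: reducing the bridging lactone 13 to 14 frees the C4 hydroxyl and turns C8 into an aldehyde for chain extension in one operation. The reduction has to distinguish the lactone from a tert-butyl ester and leave the peroxide alone.

**O1–C6 (and O2–C3).** Bicycle 13 is opened at O1–C6 to hydroperoxide 12, and 12 at O2–C3 to the doubly unsaturated lactone ester 10 and hydrogen peroxide 11. This is the bond on which the route depends: while the C4 oxygen and C7 are tied by C8, a peroxide oxygen anchored on C3 can reach C6 from one face only. Hydroperoxide 12 is not treated as a stock compound, because any base that forms it would also revert it or close it, so it is generated and consumed in one flask.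

**C6=C7 and O(C4)–C8.** Lactone 10 is cut by ring-closing metathesis to acrylate 9, and 9 to tertiary alcohol 7 and acryloyl chloride 8. Ring closure gives the Z geometry the lactone needs by construction. An open-chain aldol-type assembly of the same carbons would give an (E)-enoate that cannot reach the C4 oxygen.

**C2=C3.** Alcohol 7 comes from diol 4 and ylide 5 through aldehyde 6, and 4 from ester 3. The enoate is installed before the lactone exists, so no ester has to be reduced next to an unsaturated lactone.

**C4–C5.** Ester 3 is cut to methyl pyruvate 1 and 2-methylpropene 2. An enantioselective carbonyl-ene reaction sets C4, the only stereocentre not derived from another, and delivers the methallyl group that later becomes C5, C6 and the C6 methyl.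

**Reagent fragments.** Salt 17 comes from 15 through 16, and sulfone 27 from 24 and 25 through 26.

## Alternatives that were turned down

**Alternative 1:** Both side arms are traced back to vinyl groups (C1=C2 on C3, C7=C8 on C6), and these to the single C2=C7 alkene of the 2,3-dioxabicyclo[2.2.2]oct-5-ene A1, which carries the C4 methyl and a silyl ether. Forward, the second-generation Grubbs catalyst under ethylene opens that alkene and gives the monocyclic cis-3,6-divinyl-1,2-dioxane A2; no ring is formed.
- For: the bicycle fixes the cis relationship of the C3 and C6 arms for both centres at once. On C3 this is stronger than the chosen route, which relies on equilibration there.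
- Against: C4 has to be placed relative to the peroxide bridge by facial selectivity alone (methyl against silyloxy on the neighbouring sp3 carbon). A bicyclo[2.2.2]octene has little strain to drive ethenolysis, and the carbene must leave an allylic O–O bond alone.
- Against: A2 is far from 29. One vinyl group needs anti-Markovnikov functionalisation and two oxidations beside the peroxide, the two vinyl groups must be told apart, the tertiary silyl ether must be cleaved and lactonised, and eight chain carbons are still missing.
- Comparison: the chosen route sets C4 by an enantioselective catalytic reaction and C6 by the bridge, and its key-step product already has C1 at the ester level and C8 as the chain handle.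

**Alternative 2:** O1–C6, C5–C6 and the lactone O–C4 bond are cut in one operation, back to allylic hydroperoxide A3 and ynone dimethyl ketal A4. Forward, Me3SiOTf ionises A4, A3 exchanges onto it, the isopropenyl terminus attacks the peroxycarbenium ion (closing the dioxane), and the tert-butyl ester captures the C4 cation (closing the γ-lactone), giving A5 with the chain attached as an alkyne.
- For: both rings, one C–C and two C–O bonds and the chain handle arise in one flask, and the cis ring fusion follows from the five-membered capture. On step economy and convergence it is clearly stronger than the chosen route.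
- Against: C6 is decided by whether methyl or alkynyl sits axial in a chair transition state, two groups of similar small size, so the hardest centre is left to a weak conformational preference.
- Against: the C4 cation can lose a proton instead of being trapped, the propargylic cation has a second electrophilic site, and A3 is needed as a single enantiomer although the usual routes to allylic hydroperoxides give racemates.
- Comparison: the chosen route is longer but replaces the selectivity question at C6 by a geometric constraint.

**Alternative 3:** The cut is at C4=C5 of a 3,6-dihydro-1,2-dioxine, back to bis-vinyl peroxide A6. Forward, a chiral ruthenium catalyst of the second-generation Grubbs type joins the C4 isopropenyl group to one of the two diastereotopic vinyl groups on C6 and gives A7, with the remaining vinyl group cis to the C3 arm.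
- For: C6 is created catalytically from a prochiral carbon, and A7 carries the C1 ester and a vinyl handle. As a way of making a quaternary peroxy carbon without a pre-existing ring it is more general than the chosen one.
- Against: the tertiary, doubly allylic peroxide A6 is hard to assemble and prone to ionise. The choice between the vinyl groups rests on catalyst discrimination overlaid on the existing C3 centre, in a closure to a trisubstituted alkene.
- Against: after the key step C4 is still sp2, so a Markovnikov, cis-selective oxygenation of C4=C5 by the C1 acid (for example halolactonisation and dehalogenation beside the peroxide) is still required.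
- Comparison: the chosen route makes C4 first and lets it dictate C6 through the bridge, so after its key step all three stereocentres and both oxygen functions at C3/C4 are in place.

Key step: step 6

Remark: only compounds that contribute atoms to 29 or are made on the way are numbered. tBu-box stands for 2,2'-(propane-2,2-diyl)bis(4-tert-butyl-4,5-dihydro-1,3-oxazole). The ligand, metal salts and simple reagents are taken as purchasable, and hydrogen peroxide 11 is used in step 6 as its urea adduct.

## Route

Step 1
Reactants: 1 methyl pyruvate; 2 2-methylpropene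
Product: 3 methyl (2R)-2-hydroxy-2,4-dimethylpent-4-enoate
Conditions: [Cu((R,R)-tBu-box)](SbF6)2 (10 mol %, from CuCl2, the ligand and AgSbF6), excess 2, CH2Cl2, 25–40 °C, sealed vessel
Reagents that add atoms: none
Why: Enantioselective carbonyl-ene reaction of a pyruvate ester with a 1,1-disubstituted alkene under a cationic bisoxazoline complex of divalent copper, a known process; the ketone and ester oxygens chelate copper, one tert-butyl group blocks the si face of the ketone, and 2 should attack the re face to give the R carbinol that becomes C4. The (R,R) ligand is chosen because the (S,S) complex is known to direct nucleophiles to the si face of chelated pyruvate.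

Step 2
Reactants: 3 methyl (2R)-2-hydroxy-2,4-dimethylpent-4-enoate
Product: 4 (2R)-2,4-dimethylpent-4-ene-1,2-diol
Conditions: LiAlH4, Et2O, 0 °C
Reagents that add atoms: none
Why: Hydride reduction of the ester to the primary alcohol; the stereocentre is not touched, and reducing here means no ester has to be reduced later beside a lactone.

Step 3
Reactants: 4 (2R)-2,4-dimethylpent-4-ene-1,2-diol; 5 tert-butyl (triphenylphosphoranylidene)acetate
Product: 7 tert-butyl (2E,4R)-4-hydroxy-4,6-dimethylhepta-2,6-dienoate, via hydroxy aldehyde 6 (not isolated)
Conditions: SO3·pyridine, iPr2NEt, DMSO/CH2Cl2, 0 °C; then 5, rt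
Reagents that add atoms: none
Why: Parikh–Doering oxidation touches only the primary alcohol (the tertiary one cannot be oxidised and the 1,2-diol is not cleaved); aldehyde 6, which has no α-hydrogen, is trapped in the same flask by the stabilised ylide in an E-selective Wittig reaction.

Step 4
Reactants: 7 tert-butyl (2E,4R)-4-hydroxy-4,6-dimethylhepta-2,6-dienoate; 8 acryloyl chloride
Product: 9 tert-butyl (2E,4R)-4,6-dimethyl-4-(prop-2-enoyloxy)hepta-2,6-dienoate
Conditions: LiN(SiMe3)2, THF, −78 °C; then 8, −78 → 0 °C
Reagents that add atoms: none
Why: O-acylation of a hindered tertiary alkoxide with an acid chloride; the alcohol is deprotonated first because it is too hindered for amine-mediated acylation, and the (E)-enoate cannot lactonise onto the alkoxide.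

Step 5
Reactants: 9 tert-butyl (2E,4R)-4,6-dimethyl-4-(prop-2-enoyloxy)hepta-2,6-dienoate
Product: 10 tert-butyl (2E)-3-[(2R)-2,4-dimethyl-6-oxo-3,6-dihydro-2H-pyran-2-yl]prop-2-enoate
Conditions: second-generation Grubbs catalyst RuCl2(=CHPh)(H2IMes)(PCy3) (5 mol %), toluene, 80 °C
Reagents that add atoms: none
Why: Ring-closing metathesis of an acrylate with a 1,1-disubstituted alkene, a standard route to 4-methyl-5,6-dihydropyran-2-ones; the six-membered ring enforces the Z geometry, and the internal electron-poor enoate is a far poorer metathesis partner than the methallyl group.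

Step 6
Reactants: 10 tert-butyl (2E)-3-[(2R)-2,4-dimethyl-6-oxo-3,6-dihydro-2H-pyran-2-yl]prop-2-enoate; 11 hydrogen peroxide
Product: 13 tert-butyl 2-[(1R,4R,5R)-1,5-dimethyl-7-oxo-2,3,6-trioxabicyclo[3.3.1]nonan-4-yl]acetate, via hydroperoxide 12 (not isolated)
Conditions: 11 as its urea adduct (5 equiv), Et2NH (2 equiv), CF3CH2OH, 0 °C → rt
Reagents that add atoms: none
Why: Proposed new method: hydroperoxide anion from 11 and Et2NH should add to C3 of the tert-butyl enoate, the ester enolate being protonated by the fluorinated alcohol to give 12, whose hydroperoxide then adds to C6, the β-carbon of the 4-methyl-5,6-dihydropyran-2-one, in a 6-exo-trig conjugate addition that forms O1–C6, closes the 1,2-dioxane and leaves the δ-lactone as the second ring of a bicyclo[3.3.1] system. The closest known reactions are the amine-mediated intramolecular conjugate addition of hydroperoxides to unsaturated esters and butenolides, the established way to close 1,2-dioxanes, and the base-catalysed addition of alkyl hydroperoxides to acrylates; new here are hydrogen peroxide as the intermolecular partner and a β,β-disubstituted lactone as the second acceptor. C6 is controlled by the tether: O1 is held through O2 and C3 on C4, so it can reach only the lactone face that carries the C3 arm, and no other C6 configuration can close. C3 is formed without bias in the first addition, but both additions are reversible under the amine, and in the chair–chair bicycle the 3R epimer has its CH2CO2tBu arm equatorial whereas the 3S epimer would hold it axial against the axial hydrogen on C5, so the 3R compound should accumulate, although the preference is modest. If hydrogen peroxide attacks C6 first, only the adduct cis to the side arm can close onto C3, and it gives the same 13, so the order of the two additions does not matter. The step needs conjugate addition to win over acyl attack at the lactone; the low basicity of the amine in CF3CH2OH, the hindered tert-butyl ester and the conjugated, β-substituted lactone carbonyl should secure this.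

Step 7
Reactants: 13 tert-butyl 2-[(1R,4R,5R)-1,5-dimethyl-7-oxo-2,3,6-trioxabicyclo[3.3.1]nonan-4-yl]acetate
Product: 14 tert-butyl 2-[(1R,4R,5R)-7-hydroxy-1,5-dimethyl-2,3,6-trioxabicyclo[3.3.1]nonan-4-yl]acetate (lactol, both configurations at the hemiacetal carbon)
Conditions: iBu2AlH (1.2 equiv), CH2Cl2, −78 °C
Reagents that add atoms: none
Why: Partial reduction of a lactone to the lactol; the aluminium hemiacetal is stable at −78 °C, tert-butyl esters react much more slowly, and dialkyl peroxides are not reduced by this hydride in the cold.

Step 8
Reactants: 15 5-bromopentan-1-ol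
Product: 16 tert-butyl[(5-bromopentyl)oxy]dimethylsilane
Conditions: tBuMe2SiCl, imidazole, CH2Cl2, 0 °C → rt
Reagents that add atoms: tert-butyldimethylsilyl chloride, CC(C)(C)[Si](C)(C)Cl
Why: Standard silylation of a primary alcohol; the ether masks the future C13 oxygen during ylide formation.

Step 9
Reactants: 16 tert-butyl[(5-bromopentyl)oxy]dimethylsilane
Product: 17 {5-[(tert-butyldimethylsilyl)oxy]pentyl}triphenylphosphonium bromide
Conditions: PPh3, MeCN, reflux
Reagents that add atoms: triphenylphosphine, c1ccc(cc1)P(c1ccccc1)c1ccccc1
Why: SN2 quaternisation of triphenylphosphine by a primary bromide.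

Step 10
Reactants: 14 tert-butyl 2-[(1R,4R,5R)-7-hydroxy-1,5-dimethyl-2,3,6-trioxabicyclo[3.3.1]nonan-4-yl]acetate; 17 {5-[(tert-butyldimethylsilyl)oxy]pentyl}triphenylphosphonium bromide
Product: 19 tert-butyl 2-[(3R,4R,6S)-6-{(2Z)-7-[(tert-butyldimethylsilyl)oxy]hept-2-en-1-yl}-4-hydroxy-4,6-dimethyl-1,2-dioxan-3-yl]acetate, via ylide 18 (not isolated)
Conditions: 17 (3 equiv), NaN(SiMe3)2 (2.9 equiv), THF, 0 °C; then 14, −78 °C → rt
Reagents that add atoms: none
Why: Wittig olefination of a lactol through its hydroxy aldehyde tautomer with an excess of non-stabilised ylide; the bridge carbonyl C8 becomes C8=C9, C9–C13 come from 18, and the (mainly Z) geometry is irrelevant because the bond is saturated next. The ylide is a weaker base than an ester enolate and no free amide base is left, which should keep C2 from being deprotonated in the cold.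

Step 11
Reactants: 19 tert-butyl 2-[(3R,4R,6S)-6-{(2Z)-7-[(tert-butyldimethylsilyl)oxy]hept-2-en-1-yl}-4-hydroxy-4,6-dimethyl-1,2-dioxan-3-yl]acetate
Product: 20 tert-butyl 2-[(3R,4R,6S)-6-{7-[(tert-butyldimethylsilyl)oxy]heptyl}-4-hydroxy-4,6-dimethyl-1,2-dioxan-3-yl]acetate
Conditions: KO2CN=NCO2K, AcOH, MeOH/CH2Cl2, 0 °C → rt
Reagents that add atoms: none
Why: Diimide, released from the azodicarboxylate salt by acetic acid, saturates the unhindered disubstituted alkene by syn hydrogen transfer and is the standard reductant for C=C bonds beside O–O bonds; ester, silyl ether and stereocentres are untouched.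

Step 12
Reactants: 20 tert-butyl 2-[(3R,4R,6S)-6-{7-[(tert-butyldimethylsilyl)oxy]heptyl}-4-hydroxy-4,6-dimethyl-1,2-dioxan-3-yl]acetate
Product: 22 2-[(3R,4R,6S)-4-hydroxy-6-(7-hydroxyheptyl)-4,6-dimethyl-1,2-dioxan-3-yl]acetic acid 1,4-lactone (γ-lactone between C1 and the C4 oxygen), via dihydroxy acid 21 (not isolated)
Conditions: CF3CO2H/CH2Cl2/H2O, 0 °C → rt; then NaHCO3, MeOH, rt
Reagents that add atoms: none
Why: Acidolysis of the tert-butyl ester frees the C1 acid, which lactonises onto the cis tertiary C4 hydroxyl (acid-catalysed acyl substitution), and the same medium cleaves the primary silyl ether; ionisation at C4 is disfavoured by the adjacent peroxide oxygen. The brief NaHCO3/MeOH treatment removes any trifluoroacetate on the primary alcohol; only the 3R,4R arrangement can give this cis-fused lactone.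

Step 13
Reactants: 22 2-[(3R,4R,6S)-4-hydroxy-6-(7-hydroxyheptyl)-4,6-dimethyl-1,2-dioxan-3-yl]acetic acid 1,4-lactone
Product: 23 2-[(3R,4R,6S)-4-hydroxy-4,6-dimethyl-6-(7-oxoheptyl)-1,2-dioxan-3-yl]acetic acid 1,4-lactone
Conditions: Dess–Martin periodinane, NaHCO3, CH2Cl2, 0 °C → rt
Reagents that add atoms: none
Why: Dess–Martin oxidation of a primary alcohol to the aldehyde under buffered, non-basic conditions that neither reduce the peroxide nor enolise the lactone.

Step 14
Reactants: 24 (E)-cinnamyl bromide; 25 1-phenyl-1H-tetrazole-5-thiol
Product: 26 1-phenyl-5-{[(2E)-3-phenylprop-2-en-1-yl]sulfanyl}-1H-tetrazole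
Conditions: K2CO3, acetone, rt
Reagents that add atoms: none
Why: SN2 S-alkylation of the thiolate by a primary allylic bromide.

Step 15
Reactants: 26 1-phenyl-5-{[(2E)-3-phenylprop-2-en-1-yl]sulfanyl}-1H-tetrazole; 11 hydrogen peroxide
Product: 27 1-phenyl-5-{[(2E)-3-phenylprop-2-en-1-yl]sulfonyl}-1H-tetrazole
Conditions: 11 (30% aq.), (NH4)6Mo7O24·4H2O (10 mol %), EtOH, 0 °C → rt
Reagents that add atoms: none
Why: Molybdate-catalysed oxidation of a sulfide to the sulfone, the usual preparation of tetrazolyl sulfones; the styrene double bond is not epoxidised under these conditions.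

Step 16
Reactants: 23 2-[(3R,4R,6S)-4-hydroxy-4,6-dimethyl-6-(7-oxoheptyl)-1,2-dioxan-3-yl]acetic acid 1,4-lactone; 27 1-phenyl-5-{[(2E)-3-phenylprop-2-en-1-yl]sulfonyl}-1H-tetrazole
Product: 29 plakortolide Q, 2-[(3R,4R,6S)-4-hydroxy-4,6-dimethyl-6-[(7E,9E)-10-phenyldeca-7,9-dien-1-yl]-1,2-dioxan-3-yl]acetic acid 1,4-lactone, via 13Z isomer 28 (not isolated)
Conditions: 27 (1.3 equiv), KN(SiMe3)2 (1.2 equiv), DME, −78 °C; then 23, −78 °C → rt; then I2 (5 mol %), CH2Cl2, daylight, rt
Reagents that add atoms: none
Why: Julia–Kocienski olefination: the pre-formed allylic sulfonyl anion, too weak a base to enolise the lactone, adds to the aldehyde and Smiles rearrangement with loss of SO2 and the tetrazolate forms C13=C14. Allylic sulfones give the new bond with imperfect geometry, so the crude diene is equilibrated with catalytic iodine to the conjugated E,E isomer, the thermodynamic one; the stereocentres are remote and untouched.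

## Compound list

1 | methyl pyruvate | CC(=O)C(=O)OC | starting material
2 | 2-methylpropene | CC(C)=C | starting material
3 | methyl (2R)-2-hydroxy-2,4-dimethylpent-4-enoate | COC(=O)[C@](C)(O)CC(C)=C | intermediate
4 | (2R)-2,4-dimethylpent-4-ene-1,2-diol | OC[C@](C)(O)CC(C)=C | intermediate
5 | tert-butyl (triphenylphosphoranylidene)acetate | CC(C)(C)OC(=O)C=P(c1ccccc1)(c1ccccc1)c1ccccc1 | starting material
6 | (2R)-2-hydroxy-2,4-dimethylpent-4-enal | O=C[C@](C)(O)CC(C)=C | intermediate (not isolated)
7 | tert-butyl (2E,4R)-4-hydroxy-4,6-dimethylhepta-2,6-dienoate | CC(C)(C)OC(=O)/C=C/[C@](C)(O)CC(C)=C | intermediate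
8 | acryloyl chloride | C=CC(=O)Cl | starting material
9 | tert-butyl (2E,4R)-4,6-dimethyl-4-(prop-2-enoyloxy)hepta-2,6-dienoate | CC(C)(C)OC(=O)/C=C/[C@](C)(OC(=O)C=C)CC(C)=C | intermediate
10 | tert-butyl (2E)-3-[(2R)-2,4-dimethyl-6-oxo-3,6-dihydro-2H-pyran-2-yl]prop-2-enoate | CC(C)(C)OC(=O)/C=C/[C@@]1(C)CC(C)=CC(=O)O1 | intermediate
11 | hydrogen peroxide | OO | starting material
12 | tert-butyl (3R)-3-[(2R)-2,4-dimethyl-6-oxo-3,6-dihydro-2H-pyran-2-yl]-3-hydroperoxypropanoate | CC(C)(C)OC(=O)C[C@@H](OO)[C@@]1(C)CC(C)=CC(=O)O1 | intermediate (not isolated)
13 | tert-butyl 2-[(1R,4R,5R)-1,5-dimethyl-7-oxo-2,3,6-trioxabicyclo[3.3.1]nonan-4-yl]acetate | CC(C)(C)OC(=O)C[C@H]1OO[C@]2(C)C[C@@]1(C)OC(=O)C2 | intermediate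
14 | tert-butyl 2-[(1R,4R,5R)-7-hydroxy-1,5-dimethyl-2,3,6-trioxabicyclo[3.3.1]nonan-4-yl]acetate | CC(C)(C)OC(=O)C[C@H]1OO[C@]2(C)C[C@@]1(C)OC(O)C2 | intermediate
15 | 5-bromopentan-1-ol | OCCCCCBr | starting material
16 | tert-butyl[(5-bromopentyl)oxy]dimethylsilane | CC(C)(C)[Si](C)(C)OCCCCCBr | intermediate
17 | {5-[(tert-butyldimethylsilyl)oxy]pentyl}triphenylphosphonium bromide | CC(C)(C)[Si](C)(C)OCCCCC[P+](c1ccccc1)(c1ccccc1)c1ccccc1.[Br-] | intermediate
18 | {5-[(tert-butyldimethylsilyl)oxy]pentylidene}triphenylphosphorane | CC(C)(C)[Si](C)(C)OCCCCC=P(c1ccccc1)(c1ccccc1)c1ccccc1 | intermediate (not isolated)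
19 | tert-butyl 2-[(3R,4R,6S)-6-{(2Z)-7-[(tert-butyldimethylsilyl)oxy]hept-2-en-1-yl}-4-hydroxy-4,6-dimethyl-1,2-dioxan-3-yl]acetate | C[C@]1(C/C=C\CCCCO[Si](C)(C)C(C)(C)C)C[C@@](C)(O)[C@@H](CC(=O)OC(C)(C)C)OO1 | intermediate
20 | tert-butyl 2-[(3R,4R,6S)-6-{7-[(tert-butyldimethylsilyl)oxy]heptyl}-4-hydroxy-4,6-dimethyl-1,2-dioxan-3-yl]acetate | C[C@]1(CCCCCCCO[Si](C)(C)C(C)(C)C)C[C@@](C)(O)[C@@H](CC(=O)OC(C)(C)C)OO1 | intermediate
21 | 2-[(3R,4R,6S)-4-hydroxy-6-(7-hydroxyheptyl)-4,6-dimethyl-1,2-dioxan-3-yl]acetic acid | C[C@]1(CCCCCCCO)C[C@@](C)(O)[C@@H](CC(=O)O)OO1 | intermediate (not isolated)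
22 | 2-[(3R,4R,6S)-4-hydroxy-6-(7-hydroxyheptyl)-4,6-dimethyl-1,2-dioxan-3-yl]acetic acid 1,4-lactone | C[C@]1(CCCCCCCO)C[C@@]2(C)OC(=O)C[C@H]2OO1 | intermediate
23 | 2-[(3R,4R,6S)-4-hydroxy-4,6-dimethyl-6-(7-oxoheptyl)-1,2-dioxan-3-yl]acetic acid 1,4-lactone | C[C@]1(CCCCCCC=O)C[C@@]2(C)OC(=O)C[C@H]2OO1 | intermediate
24 | (E)-cinnamyl bromide | BrC/C=C/c1ccccc1 | starting material
25 | 1-phenyl-1H-tetrazole-5-thiol | Sc1nnnn1-c1ccccc1 | starting material
26 | 1-phenyl-5-{[(2E)-3-phenylprop-2-en-1-yl]sulfanyl}-1H-tetrazole | C(/C=C/c1ccccc1)Sc1nnnn1-c1ccccc1 | intermediate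
27 | 1-phenyl-5-{[(2E)-3-phenylprop-2-en-1-yl]sulfonyl}-1H-tetrazole | O=S(=O)(C/C=C/c1ccccc1)c1nnnn1-c1ccccc1 | intermediate
28 | (13Z,15E) isomer of plakortolide Q | C[C@]1(CCCCCC\C=C/C=C/c2ccccc2)C[C@@]2(C)OC(=O)C[C@H]2OO1 | intermediate (not isolated)
29 | plakortolide Q | C[C@]1(CCCCCC/C=C/C=C/c2ccccc2)C[C@@]2(C)OC(=O)C[C@H]2OO1 | target

## Step count and least certain steps

Total: 16 steps. Longest linear sequence: 12 steps (steps 1–7, 10–13 and 16).

**Step 6 (key step, proposed new method).** Most likely to go wrong: the intermolecular addition of hydroperoxide anion to the hindered tert-butyl enoate may be too slow or lie on the side of the reactants. That leaves time for acyl attack on the lactone by peroxide or amine and for oxidation of the amine. Equilibration at C3 may also stay incomplete, since the equatorial preference is small. A C3 epimer would be recognised and removed after step 12, where only the 3R series can close the cis-fused lactone. Fallback (known chemistry, electrophilic instead of nucleophilic activation of the two alkenes): starting from 10, Hg(OAc)2 (2.2 equiv) and 11 with a trace of HClO4 in CH2Cl2 should effect a double peroxymercuration. Divalent mercury adds to the α-carbons C7 and C2 and the peroxide oxygens to C6 and C3, under the same tether constraint, to give the bis(acetoxymercurio) bicycle F1. Its two C–Hg bonds, both α to carbonyl groups, are cleaved with dilute HCl in THF, which returns the route at 13. Both elements are established: cyclic peroxides from dienes, hydrogen peroxide and mercury salts, and β-peroxymercuration of α,β-unsaturated esters.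

**Step 10.** Most likely to go wrong: deprotonation at C2 by the ylide or by the alkoxide of the opened lactol, followed by expulsion of O2 from C3 (retro-conjugate addition, opening the dioxane), and slow reduction of the O–O bond by phosphorus species during a sluggish lactol olefination. Fallback (the arm is carried as a carboxylate, which cannot be enolised under these conditions):
- Starting from 13, CF3CO2H in CH2Cl2 gives the bridged lactone acid F2.
- iBu2AlH (3 equiv, −78 °C) gives the lactol acid F3.
- Excess ylide 18 gives the unsaturated hydroxy acid F4.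
- Aqueous CF3CO2H, as in step 12, lactonises and desilylates F4 to the unsaturated hydroxy lactone F5.
- Diimide reduction as in step 11 returns the route at 22.

**Step 4.** Most likely to go wrong: slow acylation of the hindered tertiary alkoxide, so that polymerisation of the acid chloride or conjugate addition of the alkoxide to the acrylate competes. Fallback (the lactone alkene is made by olefination instead of metathesis):
- Starting from 7, bromoacetyl bromide and pyridine give bromoacetate F6; this reagent is more electrophilic and offers no conjugate pathway.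
- Arbuzov reaction with P(OEt)3 gives phosphonoacetate F7.
- Ozonolysis of the 1,1-disubstituted alkene (O3, CH2Cl2/MeOH, −78 °C; Me2S; the enoate is far less reactive) gives methyl ketone F8.
- Intramolecular Horner–Wadsworth–Emmons reaction (LiCl, iPr2NEt, MeCN) closes C6=C7 and returns the route at 10.

**Step 16.** Most likely to go wrong: poor control of the C13=C14 geometry, which makes the outcome depend on the iodine equilibration; and enolisation of the aldehyde or of the lactone (with ring opening at C3) if any free amide base remains. Fallback (phosphonate instead of sulfone olefination): starting from 23, the anion of diethyl cinnamylphosphonate (LiN(SiMe3)2, THF, −78 °C → rt) in a Horner–Wadsworth–Emmons reaction should give the E,E diene directly, arriving at 29 without a new intermediate.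

**Step 1.** Most likely to go wrong: low reactivity of the ketone toward a gaseous alkene and erosion of the enantioselectivity at the temperature needed. Fallback (chiral pool with self-regeneration of the stereocentre):
- (S)-Lactic acid and pivalaldehyde (acid catalysis, azeotropic water removal) give the cis dioxolanone F9.
- Its lithium enolate (LiN(iPr)2, THF, −78 °C) is alkylated by 3-bromo-2-methylpropene anti to the tert-butyl group, giving F10.
- Acidic methanolysis of F10 returns the route at 3.

## Further compounds

F1 | step 6 | tert-butyl 2-(acetoxymercurio)-2-[(1R,4S,5R)-8-(acetoxymercurio)-1,5-dimethyl-7-oxo-2,3,6-trioxabicyclo[3.3.1]nonan-4-yl]acetate (C–Hg carbons unassigned) | CC(C)(C)OC(=O)C([Hg]OC(C)=O)[C@H]1OO[C@]2(C)C[C@@]1(C)OC(=O)C2[Hg]OC(C)=O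
F2 | step 10 | 2-[(1R,4R,5R)-1,5-dimethyl-7-oxo-2,3,6-trioxabicyclo[3.3.1]nonan-4-yl]acetic acid | OC(=O)C[C@H]1OO[C@]2(C)C[C@@]1(C)OC(=O)C2
F3 | step 10 | 2-[(1R,4R,5R)-7-hydroxy-1,5-dimethyl-2,3,6-trioxabicyclo[3.3.1]nonan-4-yl]acetic acid | OC(=O)C[C@H]1OO[C@]2(C)C[C@@]1(C)OC(O)C2
F4 | step 10 | 2-[(3R,4R,6S)-6-{(2Z)-7-[(tert-butyldimethylsilyl)oxy]hept-2-en-1-yl}-4-hydroxy-4,6-dimethyl-1,2-dioxan-3-yl]acetic acid | C[C@]1(C/C=C\CCCCO[Si](C)(C)C(C)(C)C)C[C@@](C)(O)[C@@H](CC(=O)O)OO1
F5 | step 10 | 2-[(3R,4R,6S)-4-hydroxy-6-[(2Z)-7-hydroxyhept-2-en-1-yl]-4,6-dimethyl-1,2-dioxan-3-yl]acetic acid 1,4-lactone | C[C@]1(C/C=C\CCCCO)C[C@@]2(C)OC(=O)C[C@H]2OO1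
F6 | step 4 | tert-butyl (2E,4R)-4-(2-bromoacetoxy)-4,6-dimethylhepta-2,6-dienoate | CC(C)(C)OC(=O)/C=C/[C@](C)(OC(=O)CBr)CC(C)=C
F7 | step 4 | tert-butyl (2E,4R)-4-[2-(diethoxyphosphoryl)acetoxy]-4,6-dimethylhepta-2,6-dienoate | CC(C)(C)OC(=O)/C=C/[C@](C)(OC(=O)CP(=O)(OCC)OCC)CC(C)=C
F8 | step 4 | tert-butyl (2E,4R)-4-[2-(diethoxyphosphoryl)acetoxy]-4-methyl-6-oxohept-2-enoate | CC(C)(C)OC(=O)/C=C/[C@](C)(OC(=O)CP(=O)(OCC)OCC)CC(C)=O
F0 | step 16 | none | none
F9 | step 1 | (2S,5S)-2-tert-butyl-5-methyl-1,3-dioxolan-4-one | C[C@@H]1O[C@H](C(C)(C)C)OC1=O
F10 | step 1 | (2S,5R)-2-tert-butyl-5-methyl-5-(2-methylprop-2-en-1-yl)-1,3-dioxolan-4-one | C[C@]1(CC(C)=C)O[C@H](C(C)(C)C)OC1=O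
A1 | alternative 1 | 8-[(tert-butyldimethylsilyl)oxy]-1,8-dimethyl-2,3-dioxabicyclo[2.2.2]oct-5-ene | C[C@@]12C[C@@](C)(O[Si](C)(C)C(C)(C)C)[C@@H](C=C1)OO2
A2 | alternative 1 | cis-3,6-divinyl-4,6-dimethyl-1,2-dioxan-4-yl tert-butyldimethylsilyl ether | C=C[C@@]1(C)C[C@@](C)(O[Si](C)(C)C(C)(C)C)[C@@H](C=C)OO1
A3 | alternative 2 | tert-butyl (3R)-3-hydroperoxy-4-methylpent-4-enoate | CC(=C)[C@H](OO)CC(=O)OC(C)(C)C
A4 | alternative 2 | tert-butyl[(8,8-dimethoxynon-6-yn-1-yl)oxy]diphenylsilane | COC(C)(OC)C#CCCCCCO[Si](c1ccccc1)(c1ccccc1)C(C)(C)C
A5 | alternative 2 | bicyclic peroxy lactone with a C6 alkynyl chain | CC(C)(C)[Si](OCCCCCC#C[C@@]1(C)C[C@@]2(C)OC(=O)C[C@H]2OO1)(c1ccccc1)c1ccccc1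
A6 | alternative 3 | tert-butyl (3R)-4-methyl-3-[(3-methylpenta-1,4-dien-3-yl)peroxy]pent-4-enoate | C=CC(C)(C=C)OO[C@H](CC(=O)OC(C)(C)C)C(C)=C
A7 | alternative 3 | 3,6-dihydro-1,2-dioxine with the C6 vinyl group cis to the C3 side chain | C=C[C@@]1(C)C=C(C)[C@@H](CC(=O)OC(C)(C)C)OO1
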